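Of the starting material charged on Friday, 22.8% stands neither as target nor as isomer of the product at 20.0 min, and what follows is carried by how the two products divide the rest.

| flask | starting material | remark | time |
|---|---|---|---|
| Friday's | 0.025 M | run made earlier |  |
| flask | 0.050 M |  | 1.5 h |

Friday's run (percent of the starting material charged)

| time / min | isomer of the product / % | target / % |
|---|---|---|
| 1.50 | 29.4 | 40.0 |
| 5.00 | 33.6 | 43.7 |
| 8.00 | 32.9 | 44.4 |
| 12.0 | 34.3 | 44.2 |
| 20.0 | 33.5 | 43.7 |

(scatter of a reading: 0.5 percentage points)

* share of isomer of the product in isomer of the product plus target at 10 s
* share of isomer of the product in isomer of the product plus target at 1.5 h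
* which of isomer of the product and target there is more of at 1.5 h

- the numbers in the tables scatter by 0.5 percentage points (one standard deviation)

The division is carried here as the end share S = c(isomer of the product)/(c(isomer of the product) + c(target)), summed over Friday's readings: 43.1%.

Friday's product sum runs into a level of 77.6% and already stands at 69.4% at 1.50 min, so the knee lies before the first reading. Taken as first order, that rise has a constant of 1.50 min⁻¹ and a half-time of 27.7 s. On Friday's charge, then, 10 s falls on the opening rise. Friday's share reads flat within the scatter from 1.50 min onward, and S lies below 0.5, so this reckoning puts the new flask's share at 1.5 h at S, with target ahead. The first reading comes 9.00 times later than 10 s, however, and a flat share and one rising from zero pass equally through these readings. This reckoning therefore leaves the early share open, where the forecast commits to 43%. The forecast gives 43.3% at the end, with target ahead, and its ground reads: “The constant ratio suggests either parallel formation under kinetic control or a rapidly established equilibrium.”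

The new flask gives 18.8% at 10 s, which is 24 percentage points below the forecast and below S, and 43.3% at 1.5 h, with target ahead.

starting material ⇌ intermediate A (K = 1.70, k = 0.210 s⁻¹); starting material ⇌ intermediate B (K = 33.1, k = 0.0693 s⁻¹); intermediate B → target (k = 0.172 s⁻¹); intermediate A → decomposed reagent (k = 0.00337 s⁻¹); 2 starting material → homo dimer (k = 1.25 L mol⁻¹ s⁻¹); target ⇌ isomer of the product (K = 0.763, k = 0.0611 s⁻¹) Target and isomer of the product relax by their own step, both ways together, with a half-life of 0.0818 min, short against 1.5 h. From the new flask's 29.0% of isomer at 1.5 h, S gives 38.3% of target, against 38.0% found. The neighbour flask at 0.013 M holds 36.2% of isomer at 1.5 h, from which S gives 47.8% of target, and it holds 47.4%.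

The readings come from a simulation for substances that don't exist; noise was put on by code.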